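Remark on the chemistry: lactols 10, 15, 26 and 31 are carried as mixtures of anomers, because the anomeric carbon becomes a carbonyl or a carbinol carbon in the next step.

## Analysis of the target

The target is a B-type proanthocyanidin trimer in which epicatechin gallate (top unit) is joined through C4 to C8 of epigallocatechin gallate (middle unit), whose C4 is joined in turn to C8 of catechin gallate (bottom unit). Each unit is a 2-arylchroman (rings A and C, with ring B on C2) that carries a galloyl ester on O3; the bottom unit keeps a C4 methylene, whereas C4 of the other two is a diarylmethine. Of the eight stereocentres, C2 and C3 of the bottom unit are trans as in (+)-catechin, and the middle and top units share one pattern, with the C2 aryl group and the C3 oxygen cis (both α) and the C4 aryl bond trans to O3 (β). The sensitive groups are twenty-two free phenols, among them four pyrogallol rings that oxidise easily, three galloyl esters that do not survive strong nucleophiles or bases, and two interflavan bonds that are doubly benzylic to phloroglucinol rings and ionise under acid. The hard points are the configuration at C4 and the ring position (C8, not C6) of each interflavan bond, the 2,3-cis relation in two units, and the fact that the three units differ, so that no unit can be made by copying another. The strategy rests on ring A of the middle unit, a phloroglucinol ring that carries C4 (through C4a) and O1 (through C8a) on neighbouring carbons, while C4 is a diarylmethine between this ring and C8 of the bottom unit. A phenol can therefore add through an ortho carbon to the β-carbon of an enal placed on C8 of the bottom unit (C4–C4a) and close ring C through its oxygen on the aldehyde carbon (O1–C2). The top unit stands in the same relation to C8 of the middle unit, so the same reaction can be used twice.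

## Retrosynthetic reasoning

**Esters and protecting groups.** The three galloyl C–O bonds of 39 are cut first, which leads to the perbenzylated ester 38 and then to triol 36 and three equivalents of acid 37. The gallate esters would not survive the hydride, enolate and organomagnesium steps, so they are put on last, all three in one operation. All phenols travel as benzyl ethers and fall in one hydrogenolysis. The three O3 atoms travel as silyl ethers (35), which are inert to every C–C bond-forming step and leave together.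

**Top unit, O1–C2 and C2–aryl.** In 35 the O1–C2 bond of the top unit is cut to give the phenol carbinol 34; the forward step is an SN2 closure by the phenol with inversion at C2. The inversion dictates a 1,2-anti relation between the carbinol and the silyloxy carbon, which is the Felkin outcome of an aryl nucleophile adding to an α-silyloxy aldehyde. The C2–aryl bond is therefore cut next, to lactol 31 and aryl bromide 32 (through Grignard reagent 33).

**Top unit, C3–O.** The oxygen at C3 is disconnected at the lactone oxidation level (31 from 30, 29 and 27). Oxygenation on the lactol itself would leave two hydroxyls to tell apart, and the later addition needs a non-chelating silyl ether on O3 only. In lactone 27 the carbonyl marks C2, and enolate 28 is attacked on the face opposite the C4 aryl group, which gives the 3,4-trans relation by substrate control.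

**Top ring C.** Lactone 27 comes from lactol 26, and 26 is cut at C4–C4a and O1–C2 into the dimer enal 24 and phenol 8 (through hydroxy aldehyde 25). This is the second use of the annulation described below. It needs the same sense of induction, because C4 of the top and of the middle unit have the same arrangement.

**Handle on the dimer.** Enal 24 is cut at the C8–vinyl bond to bromide 22 and boronate 5 (through acetal 23), and 22 comes from dimer 21 by bromination. The forward bromination has to pick C8 of the middle unit, the only free position next to a ring oxygen. A Heck reaction at this bromide, which is flanked by two oxygen substituents, would be unreliable and can end at the wrong oxidation level. The three-carbon unit therefore arrives with its alkene and its masked aldehyde in place, as boronate 5.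

**Middle unit.** Dimer 21 is taken apart like the top unit: O1–C2 to the phenol carbinol 20, C2–aryl to lactol 15 and bromide 18 (through 19), and C3–O through 14 and 13 to lactone 11 (enolate 12), which comes from lactol 10. Bromide 18 is reached from 16 through 17.

**Key disconnection.** Lactol 10 is cut at C4–C4a and O1–C2 into enal 7 and phenol 8 (through 9). These bonds are chosen because they turn the interflavan bond into a catalytic conjugate addition to an iminium ion, run close to neutral, instead of a cation coupling. Phenol 8 is symmetric and bought, and the bottom unit carries its electrophile at C8 only, so the ring position is fixed by construction. The forward step must set C4 by the catalyst.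

**Bottom unit.** Enal 7 is cut to bromide 4 and boronate 5 (through acetal 6). Bromide 4 comes from (+)-catechin 1 by benzylation (2), silylation (3) and C8 bromination. Both stereocentres of the bottom unit are taken from 1.

## Alternatives that were turned down

Alternative 1: epoxidation and syn arylation of a 4H-chromene.
- Disconnection: C2–aryl and C3–O of the middle unit, back to the 4H-chromene A1, which could be made from lactol 10 by dehydration.
- Forward key step: the C2=C3 enol ether of A1 is epoxidised by a dioxirane on the face anti to the C4 aryl group, and a triarylaluminium reagent then delivers its aryl group to C2 from the side of the new C3 oxygen, giving A2 with the 2,3-cis and 3,4-trans relations.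
- For: ring B and two stereocentres arrive in two operations, both induced from C4, and the cis relation follows from the mechanism. On step count it beats the chosen route by about four steps for this unit.
- Against: epoxides of 5,7-dioxygenated chromenes are glycal-type epoxides next to a phloroglucinol ring. They should open to a well-stabilised oxocarbenium ion, after which hydride shift to a C3 carbonyl, elimination, or loss of the syn preference can follow. The oxidant must also spare two phloroglucinol ether rings and many benzylic C–H bonds. Syn aryl transfer is established for simple aryl groups and uses three aryl groups per aluminium.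
- Comparison: the chosen route sets C3 and C2 in separate steps through stable lactone intermediates. Each step has its own control element (enolate face, Felkin addition, SN2 inversion) and its own point of correction.

Alternative 2: ring expansion of a dihydrobenzofuran to the bottom pyran.
- Disconnection: O1–C2 and C3–O of the bottom unit, back to A3, in which a 2-(α-galloyloxybenzyl)dihydrobenzofuran sits on C4 of a finished middle unit.
- Forward key step: a Lewis acid ionises the benzylic ester with help from the ring oxygen, the oxygen moves to the benzylic carbon and the gallate returns to the former furan carbon, giving A4 by double inversion.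
- For: one gallate arrives without a separate acylation, and the ring position of the interflavan bond is fixed by construction. On these two points it is as strong as or stronger than the chosen route.
- Against: the bottom unit is (+)-catechin, which can be bought with both stereocentres; here they would be built anew, with inverted configuration, on an arene already attached to C4. The Lewis acid that ionises a benzylic ester also ionises the interflavan bond and attacks benzyl ethers, and a catechol-stabilised open cation would erode the double inversion. The middle ring C and its C4 are not addressed.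
- Comparison: the chosen route reaches the bottom unit in four steps without stereochemical risk and forms the interflavan bond without strong acid.

Alternative 3: benzannulation of the middle ring A from C4 of the top unit.
- Disconnection: three C–C bonds of the middle ring A, back to the 4β-(siloxyethynyl) epicatechin derivative A5 and cyclobutenone A6.
- Forward key step: heating opens A6 by electrocyclic ring opening; cycloaddition with the siloxyalkyne of A5, a second ring opening and a six-electron electrocyclisation then lead to phenol A7.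
- For: the top–middle bond exists before the middle ring does, so C8 against C6 cannot arise and no dimer needs to be brominated. This is stronger than the chosen route, which relies on C8-selective bromination of 21. The top unit also comes from natural epicatechin, and the three oxygens of the new ring are differentiated.
- Against: A5 places a siloxyalkyne on a hindered, ionisable C4 and must survive heating. A7 is only an aryl flavan: ring C of the middle unit with three stereocentres and the bond from its C4 to C8 of the bottom unit are still to be made, now on an unsymmetrical phenol.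
- Comparison: the chosen annulation forms C4–C4a and O1–C2 in one catalytic step from a symmetric, purchasable phenol, and the same reaction serves both upper units, so one reaction type has to be optimised. The price is a longer linear sequence for the top unit.

Key step: step 5

## Route

Step 1
Reactants: 1 (+)-catechin
Product: 2 5,7,3',4'-tetra-O-benzyl-(+)-catechin
Conditions: BnBr (4.4 equiv), K2CO3, DMF, 0 °C → rt
Reagents that add atoms: benzyl bromide, BrCc1ccccc1
Why: Williamson etherification; carbonate deprotonates the four phenols but not the secondary alcohol at C3, so alkylation should stop at the tetraether and no stereocentre is touched.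

Step 2
Reactants: 2 5,7,3',4'-tetra-O-benzyl-(+)-catechin
Product: 3 5,7,3',4'-tetra-O-benzyl-3-O-(tert-butyldimethylsilyl)-(+)-catechin
Conditions: TBSCl, imidazole, DMF, rt
Reagents that add atoms: tert-butyldimethylsilyl chloride, CC(C)(C)[Si](C)(C)Cl
Why: Silylation of the only free hydroxyl; the silyl ether is inert to the organometallic, enolate and hydride steps that follow.

Step 3
Reactants: 3 5,7,3',4'-tetra-O-benzyl-3-O-(tert-butyldimethylsilyl)-(+)-catechin
Product: 4 8-bromo-5,7,3',4'-tetra-O-benzyl-3-O-(tert-butyldimethylsilyl)-(+)-catechin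
Conditions: N-bromosuccinimide (1.0 equiv), CH2Cl2, −78 °C → rt
Reagents that add atoms: N-bromosuccinimide, O=C1CCC(=O)N1Br
Why: Electrophilic aromatic bromination; in benzylated flavan-3-ols C8, between O1 and the 7-benzyloxy group, reacts before C6, which lies between two benzyloxy groups, and ring B is far less activated.

Step 4
Reactants: 4 8-bromo-5,7,3',4'-tetra-O-benzyl-3-O-(tert-butyldimethylsilyl)-(+)-catechin; 5 (E)-2-(3,3-diethoxyprop-1-en-1-yl)-4,4,5,5-tetramethyl-1,3,2-dioxaborolane
Product: 7 (E)-3-[5,7,3',4'-tetra-O-benzyl-3-O-(tert-butyldimethylsilyl)catechin-8-yl]acrylaldehyde, via diethyl acetal 6 (not isolated)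
Conditions: Pd(OAc)2 (5 mol%), SPhos (10 mol%), K3PO4, 1,4-dioxane/H2O, 80 °C; then 1 M HCl, THF, 0 °C
Reagents that add atoms: water, O
Why: Suzuki–Miyaura coupling; the dialkylbiarylphosphine is made for aryl bromides with two ortho substituents, and the alkene geometry of the boronate is retained. The allylic acetal should hydrolyse under mild acid that leaves the secondary silyl ether intact.

Step 5
Reactants: 7 (E)-3-[5,7,3',4'-tetra-O-benzyl-3-O-(tert-butyldimethylsilyl)catechin-8-yl]acrylaldehyde; 8 3,5-bis(benzyloxy)phenol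
Product: 10 (4R)-5,7-bis(benzyloxy)-4-[5,7,3',4'-tetra-O-benzyl-3-O-(tert-butyldimethylsilyl)catechin-8-yl]chroman-2-ol (anomeric mixture), via hydroxy aldehyde 9 (not isolated)
Conditions: 8 (1.5 equiv), (S)-2-[diphenyl(trimethylsilyloxy)methyl]pyrrolidine (20 mol%), PhCO2H (20 mol%), toluene, 0 °C → rt
Reagents that add atoms: none
Why: The secondary amine condenses with enal 7 to an E-configured iminium ion, one face of which is covered by the diphenyl(silyloxy)methyl group; phenol 8, by far the most nucleophilic arene present, attacks the β-carbon through an ortho carbon in an asymmetric Friedel–Crafts conjugate addition (C4–C4a), and hydrolysis of the enamine releases hydroxy aldehyde 9. The phenol oxygen then adds to the aldehyde carbon in a 6-exo-trig hemiacetalisation (O1–C2), which closes ring C of the middle unit as lactol 10. The closest known reaction type is the diarylprolinol silyl ether-catalysed Friedel–Crafts alkylation and hemiacetalisation of naphthols, sesamol and dialkoxyphenols with enals to 4-substituted chroman-2-ols. C4 is set by the catalyst: with the (S)-amine the Re face of the β-carbon should be shielded, and attack on the Si face gives the 4R configuration (bottom aryl group β); the stereocentres of the bottom unit are four bonds away and are expected to matter little, and if the sense proved opposite the (R)-amine would be used. The anomeric centre is not controlled and is removed in step 6. Ortho rather than para attack rests on hydrogen bonding of the phenolic OH in the transition state and on the fact that only the ortho adduct can drain into the lactol; the two ortho positions of 8 are equivalent. Chemoselectivity comes from the substrate, since every other arene position belongs to an aryl ether, and the excess of 8 keeps the product from reacting a second time.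

Step 6
Reactants: 10 (4R)-5,7-bis(benzyloxy)-4-[5,7,3',4'-tetra-O-benzyl-3-O-(tert-butyldimethylsilyl)catechin-8-yl]chroman-2-ol
Product: 11 (4R)-5,7-bis(benzyloxy)-4-[5,7,3',4'-tetra-O-benzyl-3-O-(tert-butyldimethylsilyl)catechin-8-yl]chroman-2-one
Conditions: (nPr4N)RuO4 (5 mol%), N-methylmorpholine N-oxide, 4 Å molecular sieves, CH2Cl2, rt
Reagents that add atoms: none
Why: (nPr4N)RuO4-catalysed oxidation of a lactol to a lactone; aryl ethers, benzyl ethers and the silyl ether are inert, and C4 is not acidic enough to epimerise.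

Step 7
Reactants: 11 (4R)-5,7-bis(benzyloxy)-4-[5,7,3',4'-tetra-O-benzyl-3-O-(tert-butyldimethylsilyl)catechin-8-yl]chroman-2-one
Product: 13 3,4-trans-5,7-bis(benzyloxy)-3-hydroxy-4-[5,7,3',4'-tetra-O-benzyl-3-O-(tert-butyldimethylsilyl)catechin-8-yl]chroman-2-one (3-OH α; 4-aryl β), via potassium enolate 12 (not isolated)
Conditions: KN(SiMe3)2, THF, −78 °C; then 2-(phenylsulfonyl)-3-phenyloxaziridine, −78 °C; aq. NH4Cl
Reagents that add atoms: 2-(phenylsulfonyl)-3-phenyloxaziridine, O=S(=O)(c1ccccc1)N1OC1c1ccccc1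
Why: Enolate hydroxylation with an N-sulfonyloxaziridine; the C4 aryl group is pseudo-axial to avoid the 5-benzyloxy group and blocks one face of the planar enolate, so oxygen should enter anti to it and give the 3,4-trans lactone.

Step 8
Reactants: 13 3,4-trans-3-hydroxy lactone
Product: 14 3,4-trans-5,7-bis(benzyloxy)-3-(tert-butyldimethylsilyloxy)-4-[5,7,3',4'-tetra-O-benzyl-3-O-(tert-butyldimethylsilyl)catechin-8-yl]chroman-2-one
Conditions: TBSOTf, 2,6-lutidine, CH2Cl2, −78 → 0 °C
Reagents that add atoms: tert-butyldimethylsilyl trifluoromethanesulfonate, CC(C)(C)[Si](C)(C)OS(=O)(=O)C(F)(F)F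
Why: Silylation of a hindered secondary alcohol with the silyl triflate; the bulky, weakly coordinating silyl ether is what the non-chelated addition in step 12 requires.

Step 9
Reactants: 14 3-silyloxy lactone
Product: 15 3,4-trans-5,7-bis(benzyloxy)-3-(tert-butyldimethylsilyloxy)-4-[5,7,3',4'-tetra-O-benzyl-3-O-(tert-butyldimethylsilyl)catechin-8-yl]chroman-2-ol (anomeric mixture)
Conditions: iBu2AlH (1.2 equiv), CH2Cl2, −78 °C; aq. potassium sodium tartrate
Reagents that add atoms: none
Why: Partial reduction of a dihydrocoumarin to the chroman-2-ol; the aluminium hemiacetal is stable at −78 °C and gives the lactol on work-up.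

Step 10
Reactants: 16 5-bromo-1,2,3-trimethoxybenzene
Product: 17 5-bromobenzene-1,2,3-triol
Conditions: BBr3, CH2Cl2, −78 °C → rt; then H2O
Reagents that add atoms: none
Why: Lewis acid cleavage of aryl methyl ethers; the aryl bromide is untouched, and the air-sensitive triol is used at once.

Step 11
Reactants: 17 5-bromobenzene-1,2,3-triol
Product: 18 5-bromo-1,2,3-tris(benzyloxy)benzene
Conditions: BnBr (3.3 equiv), K2CO3, DMF, rt, under N2
Reagents that add atoms: benzyl bromide, BrCc1ccccc1
Why: Williamson etherification of the three phenols.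

Step 12
Reactants: 15 3-silyloxy lactol; 18 5-bromo-1,2,3-tris(benzyloxy)benzene
Product: 20 (1S)-3-[2,4-bis(benzyloxy)-6-hydroxyphenyl]-2-(tert-butyldimethylsilyloxy)-3-[5,7,3',4'-tetra-O-benzyl-3-O-(tert-butyldimethylsilyl)catechin-8-yl]-1-[3,4,5-tris(benzyloxy)phenyl]propan-1-ol (1,2-anti; the other stereocentres unchanged), via aryl Grignard reagent 19 (not isolated)
Conditions: 18 (3 equiv), Mg, THF, 40 °C; then 15, THF, −78 → −20 °C; aq. NH4Cl
Reagents that add atoms: none
Why: Grignard addition to a lactol; the first equivalent opens the lactol to the magnesium phenoxide of the α-silyloxy aldehyde, and the second adds under Felkin–Anh control (C–O bond anti to the nucleophile, attack past H and not past the diarylmethyl group), which should give the 1,2-anti carbinol. Low temperature and the magnesium counter-ion keep the silyl group on O3.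

Step 13
Reactants: 20 anti phenol carbinol of the middle unit
Product: 21 [5,7,3',4',5'-penta-O-benzyl-3-O-(tert-butyldimethylsilyl)epigallocatechin]-(4β→8)-[5,7,3',4'-tetra-O-benzyl-3-O-(tert-butyldimethylsilyl)catechin]
Conditions: PPh3, diisopropyl azodicarboxylate, THF, 0 °C → rt
Reagents that add atoms: none
Why: Intramolecular Mitsunobu etherification; the phenol displaces the activated benzylic carbinol in a 6-exo-tet SN2 closure with inversion, which turns the anti carbinol into the 2,3-cis chroman. The two meta-benzyloxy groups of the aryl ring disfavour a free benzylic cation.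

Step 14
Reactants: 21 protected epigallocatechin-(4β→8)-catechin
Product: 22 derivative of 21 with bromine at C8 of the epigallocatechin unit
Conditions: N-bromosuccinimide (1.0 equiv), CH2Cl2, −78 → −30 °C
Reagents that add atoms: N-bromosuccinimide, O=C1CCC(=O)N1Br
Why: Electrophilic aromatic bromination; C8 of the middle unit is the only free position next to a ring oxygen, the type that reacts first in the monomers (step 3), while both C6 positions lie between two benzyloxy groups.

Step 15
Reactants: 22 bromide of the dimer; 5 (E)-2-(3,3-diethoxyprop-1-en-1-yl)-4,4,5,5-tetramethyl-1,3,2-dioxaborolane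
Product: 24 (E)-3-(dimer-8-yl)acrylaldehyde (enal on C8 of the epigallocatechin unit of the dimer), via diethyl acetal 23 (not isolated)
Conditions: Pd(OAc)2 (5 mol%), SPhos (10 mol%), K3PO4, 1,4-dioxane/H2O, 80 °C; then 1 M HCl, THF, 0 °C
Reagents that add atoms: water, O
Why: Suzuki–Miyaura coupling and acetal hydrolysis as in step 4; no group of the dimer reacts with the base or with dilute acid at 0 °C.

Step 16
Reactants: 24 dimer enal; 8 3,5-bis(benzyloxy)phenol
Product: 26 5,7-bis(benzyloxy)-4-(dimer-8-yl)chroman-2-ol (anomeric mixture; dimer aryl group at C4 β), via hydroxy aldehyde 25 (not isolated)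
Conditions: 8 (1.5 equiv), (S)-2-[diphenyl(trimethylsilyloxy)methyl]pyrrolidine (20 mol%), PhCO2H (20 mol%), toluene, 0 °C → rt
Reagents that add atoms: none
Why: The same iminium-catalysed Friedel–Crafts addition and hemiacetalisation as in step 5; C4 of the top unit has the same spatial arrangement as C4 of the middle unit, so the same (S)-amine is used, and the lactol is again the sink for the ortho adduct.

Step 17
Reactants: 26 top-unit lactol
Product: 27 5,7-bis(benzyloxy)-4-(dimer-8-yl)chroman-2-one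
Conditions: (nPr4N)RuO4 (5 mol%), N-methylmorpholine N-oxide, 4 Å molecular sieves, CH2Cl2, rt
Reagents that add atoms: none
Why: Lactol to lactone oxidation as in step 6.

Step 18
Reactants: 27 top-unit lactone
Product: 29 3,4-trans-3-hydroxy lactone of the top unit (3-OH α; 4-aryl β), via potassium enolate 28 (not isolated)
Conditions: KN(SiMe3)2, THF, −78 °C; then 2-(phenylsulfonyl)-3-phenyloxaziridine, −78 °C; aq. NH4Cl
Reagents that add atoms: 2-(phenylsulfonyl)-3-phenyloxaziridine, O=S(=O)(c1ccccc1)N1OC1c1ccccc1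
Why: Enolate hydroxylation as in step 7; the pseudo-axial C4 substituent, now the whole dimer, shields one face even more strongly, so the 3,4-trans product is expected.

Step 19
Reactants: 29 top-unit 3-hydroxy lactone
Product: 30 top-unit 3,4-trans-3-(tert-butyldimethylsilyloxy) lactone
Conditions: TBSOTf, 2,6-lutidine, CH2Cl2, −78 → 0 °C
Reagents that add atoms: tert-butyldimethylsilyl trifluoromethanesulfonate, CC(C)(C)[Si](C)(C)OS(=O)(=O)C(F)(F)F
Why: Silylation as in step 8.

Step 20
Reactants: 30 top-unit 3-silyloxy lactone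
Product: 31 top-unit 3,4-trans-3-(tert-butyldimethylsilyloxy)chroman-2-ol (anomeric mixture)
Conditions: iBu2AlH (1.2 equiv), CH2Cl2, −78 °C; aq. potassium sodium tartrate
Reagents that add atoms: none
Why: Partial lactone reduction as in step 9.

Step 21
Reactants: 31 top-unit 3-silyloxy lactol; 32 4-bromo-1,2-bis(benzyloxy)benzene
Product: 34 1,2-anti phenol carbinol of the top unit: 1-[3,4-bis(benzyloxy)phenyl]-3-[2,4-bis(benzyloxy)-6-hydroxyphenyl]-2-(tert-butyldimethylsilyloxy)-3-(dimer-8-yl)propan-1-ol, via aryl Grignard reagent 33 (not isolated)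
Conditions: 32 (3 equiv), Mg, THF, 40 °C; then 31, THF, −78 → −20 °C; aq. NH4Cl
Reagents that add atoms: none
Why: Grignard addition to the opened lactol under Felkin–Anh control as in step 12, expected to give the anti carbinol.

Step 22
Reactants: 34 top-unit anti phenol carbinol
Product: 35 [tetra-O-benzyl-3-O-TBS-epicatechin]-(4β→8)-[penta-O-benzyl-3-O-TBS-epigallocatechin]-(4β→8)-[tetra-O-benzyl-3-O-TBS-catechin]
Conditions: PPh3, diisopropyl azodicarboxylate, THF, 0 °C → rt
Reagents that add atoms: none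
Why: Intramolecular Mitsunobu etherification with inversion at C2 as in step 13, giving the 2,3-cis top unit. The reaction is run cold because the para-benzyloxy group of this aryl ring stabilises a benzylic cation more than the pyrogallol ring of step 13 does.

Step 23
Reactants: 35 tris-silyl trimer
Product: 36 trideca-O-benzyl trimer with free 3-OH on all three units
Conditions: nBu4NF (excess), THF, rt → 40 °C
Reagents that add atoms: none
Why: Fluoride cleavage of the three secondary silyl ethers; benzyl ethers and the interflavan bonds are stable to fluoride and mild base.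

Step 24
Reactants: 36 triol; 37 3,4,5-tris(benzyloxy)benzoic acid (three equivalents are incorporated, one on each O3)
Product: 38 docosa-O-benzyl derivative of the target (three tri-O-benzylgalloyl esters)
Conditions: 37 (4.5 equiv), dicyclohexylcarbodiimide (4.5 equiv), 4-(dimethylamino)pyridine (1.5 equiv), CH2Cl2, 0 °C → rt
Reagents that add atoms: 3,4,5-tris(benzyloxy)benzoic acid (second equivalent of 37), O=C(O)c1cc(OCc2ccccc2)c(OCc2ccccc2)c(OCc2ccccc2)c1; 3,4,5-tris(benzyloxy)benzoic acid (third equivalent of 37), O=C(O)c1cc(OCc2ccccc2)c(OCc2ccccc2)c(OCc2ccccc2)c1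
Why: Threefold Steglich esterification in which each of the three O3 hydroxyls takes up one acyl group, so that three molecules of 37 enter the product. Acyl transfer through the acylpyridinium ion is the usual way to esterify the hindered 3-OH groups of benzylated flavan-3-ols and needs neither acid nor strong base.

Step 25
Reactants: 38 perbenzylated tri-gallate
Product: 39 epicatechin gallate-(4β→8)-epigallocatechin gallate-(4β→8)-catechin gallate (CNP0321910.1)
Conditions: H2 (1 atm), Pd(OH)2/C, THF/MeOH/H2O, rt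
Reagents that add atoms: none
Why: Hydrogenolysis of all twenty-two benzyl ethers; under neutral conditions the gallate esters, the C2–O1 bonds and the interflavan bonds should remain, and no stereocentre is affected.

## Compound list

1 | (+)-catechin, (2R,3S) | O[C@H]1Cc2c(O)cc(O)cc2O[C@@H]1c1ccc(O)c(O)c1 | starting material
2 | 5,7,3',4'-tetra-O-benzyl-(+)-catechin | O[C@H]1Cc2c(OCc9ccccc9)cc(OCc9ccccc9)cc2O[C@@H]1c1ccc(OCc9ccccc9)c(OCc9ccccc9)c1 | intermediate
3 | 5,7,3',4'-tetra-O-benzyl-3-O-(tert-butyldimethylsilyl)-(+)-catechin | CC(C)(C)[Si](C)(C)O[C@H]1Cc2c(OCc9ccccc9)cc(OCc9ccccc9)cc2O[C@@H]1c1ccc(OCc9ccccc9)c(OCc9ccccc9)c1 | intermediate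
4 | 8-bromo-5,7,3',4'-tetra-O-benzyl-3-O-(tert-butyldimethylsilyl)-(+)-catechin | Brc1c(OCc9ccccc9)cc(OCc9ccccc9)c2c1O[C@H](c1ccc(OCc9ccccc9)c(OCc9ccccc9)c1)[C@@H](O[Si](C)(C)C(C)(C)C)C2 | intermediate
5 | (E)-2-(3,3-diethoxyprop-1-en-1-yl)-4,4,5,5-tetramethyl-1,3,2-dioxaborolane | CCOC(OCC)/C=C/B1OC(C)(C)C(C)(C)O1 | starting material
6 | 8-[(E)-3,3-diethoxyprop-1-enyl]-5,7,3',4'-tetra-O-benzyl-3-O-(tert-butyldimethylsilyl)catechin | CCOC(OCC)/C=C/c1c(OCc9ccccc9)cc(OCc9ccccc9)c2c1O[C@H](c1ccc(OCc9ccccc9)c(OCc9ccccc9)c1)[C@@H](O[Si](C)(C)C(C)(C)C)C2 | intermediate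
7 | (E)-3-[5,7,3',4'-tetra-O-benzyl-3-O-(tert-butyldimethylsilyl)catechin-8-yl]acrylaldehyde | O=C/C=C/c1c(OCc9ccccc9)cc(OCc9ccccc9)c2c1O[C@H](c1ccc(OCc9ccccc9)c(OCc9ccccc9)c1)[C@@H](O[Si](C)(C)C(C)(C)C)C2 | intermediate
8 | 3,5-bis(benzyloxy)phenol | Oc1cc(OCc2ccccc2)cc(OCc2ccccc2)c1 | starting material
9 | (3R)-3-[2,4-bis(benzyloxy)-6-hydroxyphenyl]-3-(protected catechin-8-yl)propanal | O=CC[C@@H](c3c(OCc9ccccc9)cc(OCc9ccccc9)c4c3O[C@H](c3ccc(OCc9ccccc9)c(OCc9ccccc9)c3)[C@@H](O[Si](C)(C)C(C)(C)C)C4)c2c(OCc9ccccc9)cc(OCc9ccccc9)cc2O | intermediate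
10 | (4R)-5,7-bis(benzyloxy)-4-(protected catechin-8-yl)chroman-2-ol, anomeric mixture | OC1C[C@@H](c3c(OCc9ccccc9)cc(OCc9ccccc9)c4c3O[C@H](c3ccc(OCc9ccccc9)c(OCc9ccccc9)c3)[C@@H](O[Si](C)(C)C(C)(C)C)C4)c2c(OCc9ccccc9)cc(OCc9ccccc9)cc2O1 | intermediate
11 | (4R)-5,7-bis(benzyloxy)-4-(protected catechin-8-yl)chroman-2-one | O=C1C[C@@H](c3c(OCc9ccccc9)cc(OCc9ccccc9)c4c3O[C@H](c3ccc(OCc9ccccc9)c(OCc9ccccc9)c3)[C@@H](O[Si](C)(C)C(C)(C)C)C4)c2c(OCc9ccccc9)cc(OCc9ccccc9)cc2O1 | intermediate
12 | potassium enolate of lactone 11 | [K+].[O-]C1=C[C@@H](c3c(OCc9ccccc9)cc(OCc9ccccc9)c4c3O[C@H](c3ccc(OCc9ccccc9)c(OCc9ccccc9)c3)[C@@H](O[Si](C)(C)C(C)(C)C)C4)c2c(OCc9ccccc9)cc(OCc9ccccc9)cc2O1 | intermediate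
13 | 3,4-trans-3-hydroxy lactone (3-OH α, 4-aryl β) | O=C1[C@H](O)[C@@H](c3c(OCc9ccccc9)cc(OCc9ccccc9)c4c3O[C@H](c3ccc(OCc9ccccc9)c(OCc9ccccc9)c3)[C@@H](O[Si](C)(C)C(C)(C)C)C4)c2c(OCc9ccccc9)cc(OCc9ccccc9)cc2O1 | intermediate
14 | 3,4-trans-3-(tert-butyldimethylsilyloxy) lactone | O=C1[C@H](O[Si](C)(C)C(C)(C)C)[C@@H](c3c(OCc9ccccc9)cc(OCc9ccccc9)c4c3O[C@H](c3ccc(OCc9ccccc9)c(OCc9ccccc9)c3)[C@@H](O[Si](C)(C)C(C)(C)C)C4)c2c(OCc9ccccc9)cc(OCc9ccccc9)cc2O1 | intermediate
15 | 3,4-trans-3-(tert-butyldimethylsilyloxy)chroman-2-ol, anomeric mixture | OC1[C@H](O[Si](C)(C)C(C)(C)C)[C@@H](c3c(OCc9ccccc9)cc(OCc9ccccc9)c4c3O[C@H](c3ccc(OCc9ccccc9)c(OCc9ccccc9)c3)[C@@H](O[Si](C)(C)C(C)(C)C)C4)c2c(OCc9ccccc9)cc(OCc9ccccc9)cc2O1 | intermediate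
16 | 5-bromo-1,2,3-trimethoxybenzene | COc1cc(Br)cc(OC)c1OC | starting material
17 | 5-bromobenzene-1,2,3-triol | Oc1cc(Br)cc(O)c1O | intermediate
18 | 5-bromo-1,2,3-tris(benzyloxy)benzene | Brc1cc(OCc2ccccc2)c(OCc2ccccc2)c(OCc2ccccc2)c1 | intermediate
19 | 3,4,5-tris(benzyloxy)phenylmagnesium bromide | Br[Mg]c1cc(OCc2ccccc2)c(OCc2ccccc2)c(OCc2ccccc2)c1 | intermediate
20 | 1,2-anti phenol carbinol of the middle unit (carbinol S) | O[C@@H](c1cc(OCc9ccccc9)c(OCc9ccccc9)c(OCc9ccccc9)c1)[C@H](O[Si](C)(C)C(C)(C)C)[C@@H](c3c(OCc9ccccc9)cc(OCc9ccccc9)c4c3O[C@H](c3ccc(OCc9ccccc9)c(OCc9ccccc9)c3)[C@@H](O[Si](C)(C)C(C)(C)C)C4)c2c(OCc9ccccc9)cc(OCc9ccccc9)cc2O | intermediate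
21 | [penta-O-benzyl-3-O-TBS-epigallocatechin]-(4β→8)-[tetra-O-benzyl-3-O-TBS-catechin] | CC(C)(C)[Si](C)(C)O[C@@H]1[C@@H](c3c(OCc9ccccc9)cc(OCc9ccccc9)c4c3O[C@H](c3ccc(OCc9ccccc9)c(OCc9ccccc9)c3)[C@@H](O[Si](C)(C)C(C)(C)C)C4)c2c(OCc9ccccc9)cc(OCc9ccccc9)cc2O[C@@H]1c1cc(OCc9ccccc9)c(OCc9ccccc9)c(OCc9ccccc9)c1 | intermediate
22 | 21 with bromine at C8 of the epigallocatechin unit | CC(C)(C)[Si](C)(C)O[C@@H]1[C@@H](c3c(OCc9ccccc9)cc(OCc9ccccc9)c4c3O[C@H](c3ccc(OCc9ccccc9)c(OCc9ccccc9)c3)[C@@H](O[Si](C)(C)C(C)(C)C)C4)c2c(OCc9ccccc9)cc(OCc9ccccc9)c(Br)c2O[C@@H]1c1cc(OCc9ccccc9)c(OCc9ccccc9)c(OCc9ccccc9)c1 | intermediate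
23 | 21 with (E)-3,3-diethoxyprop-1-enyl at C8 of the epigallocatechin unit | CC(C)(C)[Si](C)(C)O[C@@H]1[C@@H](c3c(OCc9ccccc9)cc(OCc9ccccc9)c4c3O[C@H](c3ccc(OCc9ccccc9)c(OCc9ccccc9)c3)[C@@H](O[Si](C)(C)C(C)(C)C)C4)c2c(OCc9ccccc9)cc(OCc9ccccc9)c(/C=C/C(OCC)OCC)c2O[C@@H]1c1cc(OCc9ccccc9)c(OCc9ccccc9)c(OCc9ccccc9)c1 | intermediate
24 | (E)-3-(dimer-8-yl)acrylaldehyde | CC(C)(C)[Si](C)(C)O[C@@H]1[C@@H](c3c(OCc9ccccc9)cc(OCc9ccccc9)c4c3O[C@H](c3ccc(OCc9ccccc9)c(OCc9ccccc9)c3)[C@@H](O[Si](C)(C)C(C)(C)C)C4)c2c(OCc9ccccc9)cc(OCc9ccccc9)c(/C=C/C=O)c2O[C@@H]1c1cc(OCc9ccccc9)c(OCc9ccccc9)c(OCc9ccccc9)c1 | intermediate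
25 | 3-[2,4-bis(benzyloxy)-6-hydroxyphenyl]-3-(dimer-8-yl)propanal | CC(C)(C)[Si](C)(C)O[C@@H]1[C@@H](c3c(OCc9ccccc9)cc(OCc9ccccc9)c4c3O[C@H](c3ccc(OCc9ccccc9)c(OCc9ccccc9)c3)[C@@H](O[Si](C)(C)C(C)(C)C)C4)c2c(OCc9ccccc9)cc(OCc9ccccc9)c([C@H](CC=O)c4c(OCc9ccccc9)cc(OCc9ccccc9)cc4O)c2O[C@@H]1c1cc(OCc9ccccc9)c(OCc9ccccc9)c(OCc9ccccc9)c1 | intermediate
26 | 5,7-bis(benzyloxy)-4-(dimer-8-yl)chroman-2-ol, anomeric mixture | CC(C)(C)[Si](C)(C)O[C@@H]1[C@@H](c3c(OCc9ccccc9)cc(OCc9ccccc9)c4c3O[C@H](c3ccc(OCc9ccccc9)c(OCc9ccccc9)c3)[C@@H](O[Si](C)(C)C(C)(C)C)C4)c2c(OCc9ccccc9)cc(OCc9ccccc9)c([C@H]3c4c(OCc9ccccc9)cc(OCc9ccccc9)cc4OC(O)C3)c2O[C@@H]1c1cc(OCc9ccccc9)c(OCc9ccccc9)c(OCc9ccccc9)c1 | intermediate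
27 | 5,7-bis(benzyloxy)-4-(dimer-8-yl)chroman-2-one | CC(C)(C)[Si](C)(C)O[C@@H]1[C@@H](c3c(OCc9ccccc9)cc(OCc9ccccc9)c4c3O[C@H](c3ccc(OCc9ccccc9)c(OCc9ccccc9)c3)[C@@H](O[Si](C)(C)C(C)(C)C)C4)c2c(OCc9ccccc9)cc(OCc9ccccc9)c([C@H]3c4c(OCc9ccccc9)cc(OCc9ccccc9)cc4OC(=O)C3)c2O[C@@H]1c1cc(OCc9ccccc9)c(OCc9ccccc9)c(OCc9ccccc9)c1 | intermediate
28 | potassium enolate of lactone 27 | [K+].CC(C)(C)[Si](C)(C)O[C@@H]1[C@@H](c3c(OCc9ccccc9)cc(OCc9ccccc9)c4c3O[C@H](c3ccc(OCc9ccccc9)c(OCc9ccccc9)c3)[C@@H](O[Si](C)(C)C(C)(C)C)C4)c2c(OCc9ccccc9)cc(OCc9ccccc9)c([C@H]3c4c(OCc9ccccc9)cc(OCc9ccccc9)cc4OC([O-])=C3)c2O[C@@H]1c1cc(OCc9ccccc9)c(OCc9ccccc9)c(OCc9ccccc9)c1 | intermediate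
29 | top-unit 3,4-trans-3-hydroxy lactone | CC(C)(C)[Si](C)(C)O[C@@H]1[C@@H](c3c(OCc9ccccc9)cc(OCc9ccccc9)c4c3O[C@H](c3ccc(OCc9ccccc9)c(OCc9ccccc9)c3)[C@@H](O[Si](C)(C)C(C)(C)C)C4)c2c(OCc9ccccc9)cc(OCc9ccccc9)c([C@H]3c4c(OCc9ccccc9)cc(OCc9ccccc9)cc4OC(=O)[C@@H]3O)c2O[C@@H]1c1cc(OCc9ccccc9)c(OCc9ccccc9)c(OCc9ccccc9)c1 | intermediate
30 | top-unit 3,4-trans-3-(tert-butyldimethylsilyloxy) lactone | CC(C)(C)[Si](C)(C)O[C@@H]1[C@@H](c3c(OCc9ccccc9)cc(OCc9ccccc9)c4c3O[C@H](c3ccc(OCc9ccccc9)c(OCc9ccccc9)c3)[C@@H](O[Si](C)(C)C(C)(C)C)C4)c2c(OCc9ccccc9)cc(OCc9ccccc9)c([C@H]3c4c(OCc9ccccc9)cc(OCc9ccccc9)cc4OC(=O)[C@@H]3O[Si](C)(C)C(C)(C)C)c2O[C@@H]1c1cc(OCc9ccccc9)c(OCc9ccccc9)c(OCc9ccccc9)c1 | intermediate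
31 | top-unit 3,4-trans-3-(tert-butyldimethylsilyloxy)chroman-2-ol, anomeric mixture | CC(C)(C)[Si](C)(C)O[C@@H]1[C@@H](c3c(OCc9ccccc9)cc(OCc9ccccc9)c4c3O[C@H](c3ccc(OCc9ccccc9)c(OCc9ccccc9)c3)[C@@H](O[Si](C)(C)C(C)(C)C)C4)c2c(OCc9ccccc9)cc(OCc9ccccc9)c([C@H]3c4c(OCc9ccccc9)cc(OCc9ccccc9)cc4OC(O)[C@@H]3O[Si](C)(C)C(C)(C)C)c2O[C@@H]1c1cc(OCc9ccccc9)c(OCc9ccccc9)c(OCc9ccccc9)c1 | intermediate
32 | 4-bromo-1,2-bis(benzyloxy)benzene | Brc1ccc(OCc2ccccc2)c(OCc2ccccc2)c1 | starting material
33 | 3,4-bis(benzyloxy)phenylmagnesium bromide | Br[Mg]c1ccc(OCc2ccccc2)c(OCc2ccccc2)c1 | intermediate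
34 | 1,2-anti phenol carbinol of the top unit | CC(C)(C)[Si](C)(C)O[C@@H]1[C@@H](c3c(OCc9ccccc9)cc(OCc9ccccc9)c4c3O[C@H](c3ccc(OCc9ccccc9)c(OCc9ccccc9)c3)[C@@H](O[Si](C)(C)C(C)(C)C)C4)c2c(OCc9ccccc9)cc(OCc9ccccc9)c([C@@H](c4c(OCc9ccccc9)cc(OCc9ccccc9)cc4O)[C@@H](O[Si](C)(C)C(C)(C)C)[C@@H](O)c4ccc(OCc9ccccc9)c(OCc9ccccc9)c4)c2O[C@@H]1c1cc(OCc9ccccc9)c(OCc9ccccc9)c(OCc9ccccc9)c1 | intermediate
35 | trideca-O-benzyl-tris-O3-TBS epicatechin-(4β→8)-epigallocatechin-(4β→8)-catechin | CC(C)(C)[Si](C)(C)O[C@@H]1[C@@H](c3c(OCc9ccccc9)cc(OCc9ccccc9)c4c3O[C@H](c3ccc(OCc9ccccc9)c(OCc9ccccc9)c3)[C@@H](O[Si](C)(C)C(C)(C)C)C4)c2c(OCc9ccccc9)cc(OCc9ccccc9)c([C@H]3c4c(OCc9ccccc9)cc(OCc9ccccc9)cc4O[C@H](c4ccc(OCc9ccccc9)c(OCc9ccccc9)c4)[C@@H]3O[Si](C)(C)C(C)(C)C)c2O[C@@H]1c1cc(OCc9ccccc9)c(OCc9ccccc9)c(OCc9ccccc9)c1 | intermediate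
36 | trideca-O-benzyl epicatechin-(4β→8)-epigallocatechin-(4β→8)-catechin, three free 3-OH | O[C@@H]1[C@@H](c3c(OCc9ccccc9)cc(OCc9ccccc9)c4c3O[C@H](c3ccc(OCc9ccccc9)c(OCc9ccccc9)c3)[C@@H](O)C4)c2c(OCc9ccccc9)cc(OCc9ccccc9)c([C@H]3c4c(OCc9ccccc9)cc(OCc9ccccc9)cc4O[C@H](c4ccc(OCc9ccccc9)c(OCc9ccccc9)c4)[C@@H]3O)c2O[C@@H]1c1cc(OCc9ccccc9)c(OCc9ccccc9)c(OCc9ccccc9)c1 | intermediate
37 | 3,4,5-tris(benzyloxy)benzoic acid | O=C(O)c1cc(OCc2ccccc2)c(OCc2ccccc2)c(OCc2ccccc2)c1 | starting material
38 | docosa-O-benzyl derivative of the target | O=C(O[C@@H]1[C@@H](c2c(OCc9ccccc9)cc(OCc9ccccc9)c3c2O[C@H](c2ccc(OCc9ccccc9)c(OCc9ccccc9)c2)[C@@H](OC(=O)c2cc(OCc9ccccc9)c(OCc9ccccc9)c(OCc9ccccc9)c2)C3)c2c(OCc9ccccc9)cc(OCc9ccccc9)c([C@H]3c4c(OCc9ccccc9)cc(OCc9ccccc9)cc4O[C@H](c4ccc(OCc9ccccc9)c(OCc9ccccc9)c4)[C@@H]3OC(=O)c3cc(OCc9ccccc9)c(OCc9ccccc9)c(OCc9ccccc9)c3)c2O[C@@H]1c1cc(OCc9ccccc9)c(OCc9ccccc9)c(OCc9ccccc9)c1)c1cc(OCc9ccccc9)c(OCc9ccccc9)c(OCc9ccccc9)c1 | intermediate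
39 | epicatechin gallate-(4β→8)-epigallocatechin gallate-(4β→8)-catechin gallate (CNP0321910.1) | O=C(O[C@@H]1[C@@H](c2c(O)cc(O)c3c2O[C@H](c2ccc(O)c(O)c2)[C@@H](OC(=O)c2cc(O)c(O)c(O)c2)C3)c2c(O)cc(O)c([C@H]3c4c(O)cc(O)cc4O[C@H](c4ccc(O)c(O)c4)[C@@H]3OC(=O)c3cc(O)c(O)c(O)c3)c2O[C@@H]1c1cc(O)c(O)c(O)c1)c1cc(O)c(O)c(O)c1 | target

## Step count and least certain steps

Total: 25 steps. Longest linear sequence: 23 steps (steps 1–9 and 12–25, from 1 to 39); steps 10 and 11 are a two-step branch.

**Step 5 (key step).** The 2,4,6-trioxygenated aryl group of 7 donates into the iminium ion and its two ortho substituents crowd the β-carbon, so the conjugate addition may be slow or reversible. An acid-promoted background reaction would erode facial control, and para attack or double alkylation of the phenol can compete. The fallback gives up catalyst control and sets out from bromide 4. Bromine–lithium exchange (nBuLi, THF, −78 °C) and formylation with DMF convert 4 into the 8-carbaldehyde F1. Knoevenagel condensation of F1 with 2,2-dimethyl-1,3-dioxane-4,6-dione gives the arylidene derivative F2. Conjugate addition of phenol 8 to F2 with acylative ring closure, catalysed by Yb(OTf)3 in warm nitromethane, gives the dihydrocoumarin with loss of acetone and carbon dioxide. This variant has only substrate control at C4, so the diastereomers would have to be separated by chromatography. The sequence returns to the route at lactone 11.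

**Step 16 (second annulation).** The same limits apply on a larger enal, and the C2 aryl group of the middle unit lies close to the reacting carbon and may oppose the catalyst. The fallback forms the top interflavan bond by cation coupling, without the bromide and without building ring C. (−)-Epicatechin is benzylated to the tetra-O-benzyl ether F3. Oxidation with DDQ in the presence of 2-ethoxyethanol gives the 4β-(2-ethoxyethoxy) derivative F4, and silylation gives its 3-O-TBS ether F5. Treatment of F5 with an excess of dimer 21 and TMSOTf in CH2Cl2 at −78 °C should bring C8 of the middle unit of 21 onto C4, trans to the C3 substituent. The sequence sets out from 21 and returns at 35.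

**Steps 12 and 21 (Felkin addition).** Partial chelation of magnesium by O3, or silyl migration in the alkoxide, would lower the anti selectivity or move the protecting group. The fallback replaces substrate control by reagent control. Lactone 14 is opened with one equivalent of the aryllithium made from 18 (nBuLi, THF, −78 °C) to the hydroxyaryl ketone F6; the ketone is flanked by the silyloxy and diarylmethyl groups, which should slow a second addition. F6 is reduced with the oxazaborolidine catalyst and BH3·SMe2 (Corey–Bakshi–Shibata reduction), the catalyst enantiomer chosen to give the anti carbinol. This sequence sets out from 14 and returns at 20. For the top unit the same two operations set out from lactone 30 with the aryllithium made from 32, pass through the hydroxyaryl ketone F7 and return at 34.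

**Step 14 (bromination of the dimer).** Bromination could also occur at C6 of the middle or the bottom unit, or twice. The fallback puts the carbon substituent in by chelation-directed formylation before ring C is closed. The phenol carbinol 20 is formylated ortho to the phenol with MgCl2, Et3N and paraformaldehyde, which can only reach the future C8 and gives salicylaldehyde F8. Mitsunobu closure as in step 13 gives the 8-formyl dimer F9. A Wittig reaction of F9 with (triphenylphosphoranylidene)acetaldehyde gives the enal. The sequence sets out from 20 and returns at 24.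

## Further compounds

F1 | step 5 | 5,7,3',4'-tetra-O-benzyl-3-O-(tert-butyldimethylsilyl)catechin-8-carbaldehyde | O=Cc1c(OCc9ccccc9)cc(OCc9ccccc9)c2c1O[C@H](c1ccc(OCc9ccccc9)c(OCc9ccccc9)c1)[C@@H](O[Si](C)(C)C(C)(C)C)C2
F2 | step 5 | 5-[(protected catechin-8-yl)methylidene]-2,2-dimethyl-1,3-dioxane-4,6-dione | CC1(C)OC(=O)C(=Cc2c(OCc9ccccc9)cc(OCc9ccccc9)c3c2O[C@H](c2ccc(OCc9ccccc9)c(OCc9ccccc9)c2)[C@@H](O[Si](C)(C)C(C)(C)C)C3)C(=O)O1
F3 | step 16 | 5,7,3',4'-tetra-O-benzyl-(−)-epicatechin | O[C@@H]1Cc2c(OCc9ccccc9)cc(OCc9ccccc9)cc2O[C@@H]1c1ccc(OCc9ccccc9)c(OCc9ccccc9)c1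
F4 | step 16 | 5,7,3',4'-tetra-O-benzyl-4β-(2-ethoxyethoxy)epicatechin | CCOCCO[C@H]1c2c(OCc9ccccc9)cc(OCc9ccccc9)cc2O[C@H](c2ccc(OCc9ccccc9)c(OCc9ccccc9)c2)[C@@H]1O
F5 | step 16 | 5,7,3',4'-tetra-O-benzyl-3-O-(tert-butyldimethylsilyl)-4β-(2-ethoxyethoxy)epicatechin | CCOCCO[C@H]1c2c(OCc9ccccc9)cc(OCc9ccccc9)cc2O[C@H](c2ccc(OCc9ccccc9)c(OCc9ccccc9)c2)[C@@H]1O[Si](C)(C)C(C)(C)C
F6 | step 12 | 3-[2,4-bis(benzyloxy)-6-hydroxyphenyl]-2-(tert-butyldimethylsilyloxy)-3-(protected catechin-8-yl)-1-[3,4,5-tris(benzyloxy)phenyl]propan-1-one | O=C(c1cc(OCc9ccccc9)c(OCc9ccccc9)c(OCc9ccccc9)c1)[C@H](O[Si](C)(C)C(C)(C)C)[C@@H](c3c(OCc9ccccc9)cc(OCc9ccccc9)c4c3O[C@H](c3ccc(OCc9ccccc9)c(OCc9ccccc9)c3)[C@@H](O[Si](C)(C)C(C)(C)C)C4)c2c(OCc9ccccc9)cc(OCc9ccccc9)cc2O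
F7 | step 21 | 1-[3,4-bis(benzyloxy)phenyl]-3-[2,4-bis(benzyloxy)-6-hydroxyphenyl]-2-(tert-butyldimethylsilyloxy)-3-(dimer-8-yl)propan-1-one | CC(C)(C)[Si](C)(C)O[C@@H]1[C@@H](c3c(OCc9ccccc9)cc(OCc9ccccc9)c4c3O[C@H](c3ccc(OCc9ccccc9)c(OCc9ccccc9)c3)[C@@H](O[Si](C)(C)C(C)(C)C)C4)c2c(OCc9ccccc9)cc(OCc9ccccc9)c([C@@H](c4c(OCc9ccccc9)cc(OCc9ccccc9)cc4O)[C@@H](O[Si](C)(C)C(C)(C)C)C(=O)c4ccc(OCc9ccccc9)c(OCc9ccccc9)c4)c2O[C@@H]1c1cc(OCc9ccccc9)c(OCc9ccccc9)c(OCc9ccccc9)c1
F8 | step 14 | phenol carbinol 20 with a formyl group ortho to the phenolic OH | O[C@@H](c1cc(OCc9ccccc9)c(OCc9ccccc9)c(OCc9ccccc9)c1)[C@H](O[Si](C)(C)C(C)(C)C)[C@@H](c3c(OCc9ccccc9)cc(OCc9ccccc9)c4c3O[C@H](c3ccc(OCc9ccccc9)c(OCc9ccccc9)c3)[C@@H](O[Si](C)(C)C(C)(C)C)C4)c2c(OCc9ccccc9)cc(OCc9ccccc9)c(C=O)c2O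
F9 | step 14 | dimer 21 with a formyl group at C8 of the epigallocatechin unit | CC(C)(C)[Si](C)(C)O[C@@H]1[C@@H](c3c(OCc9ccccc9)cc(OCc9ccccc9)c4c3O[C@H](c3ccc(OCc9ccccc9)c(OCc9ccccc9)c3)[C@@H](O[Si](C)(C)C(C)(C)C)C4)c2c(OCc9ccccc9)cc(OCc9ccccc9)c(C=O)c2O[C@@H]1c1cc(OCc9ccccc9)c(OCc9ccccc9)c(OCc9ccccc9)c1
A1 | alternative 1 | 5,7-bis(benzyloxy)-4-(protected catechin-8-yl)-4H-chromene | C1=C[C@@H](c3c(OCc9ccccc9)cc(OCc9ccccc9)c4c3O[C@H](c3ccc(OCc9ccccc9)c(OCc9ccccc9)c3)[C@@H](O[Si](C)(C)C(C)(C)C)C4)c2c(OCc9ccccc9)cc(OCc9ccccc9)cc2O1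
A2 | alternative 1 | protected epigallocatechin-(4β→8)-catechin with free middle 3-OH and bottom 3-O-TBS | O[C@@H]1[C@@H](c2c(OCc9ccccc9)cc(OCc9ccccc9)c3c2O[C@H](c2ccc(OCc9ccccc9)c(OCc9ccccc9)c2)[C@@H](O[Si](C)(C)C(C)(C)C)C3)c2c(OCc9ccccc9)cc(OCc9ccccc9)cc2O[C@@H]1c1cc(OCc9ccccc9)c(OCc9ccccc9)c(OCc9ccccc9)c1
A3 | alternative 2 | perbenzylated epigallocatechin gallate carrying at C4 a 2-[α-(tri-O-benzylgalloyloxy)-3,4-bis(benzyloxy)benzyl]-4,6-bis(benzyloxy)-2,3-dihydrobenzofuran-7-yl group | O=C(O[C@@H]1[C@@H](c3c(OCc9ccccc9)cc(OCc9ccccc9)c4c3O[C@@H]([C@@H](OC(=O)c3cc(OCc9ccccc9)c(OCc9ccccc9)c(OCc9ccccc9)c3)c3ccc(OCc9ccccc9)c(OCc9ccccc9)c3)C4)c2c(OCc9ccccc9)cc(OCc9ccccc9)cc2O[C@@H]1c1cc(OCc9ccccc9)c(OCc9ccccc9)c(OCc9ccccc9)c1)c1cc(OCc9ccccc9)c(OCc9ccccc9)c(OCc9ccccc9)c1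
A4 | alternative 2 | perbenzylated epigallocatechin gallate-(4β→8)-catechin gallate | O=C(O[C@@H]1[C@@H](c2c(OCc9ccccc9)cc(OCc9ccccc9)c3c2O[C@H](c2ccc(OCc9ccccc9)c(OCc9ccccc9)c2)[C@@H](OC(=O)c2cc(OCc9ccccc9)c(OCc9ccccc9)c(OCc9ccccc9)c2)C3)c2c(OCc9ccccc9)cc(OCc9ccccc9)cc2O[C@@H]1c1cc(OCc9ccccc9)c(OCc9ccccc9)c(OCc9ccccc9)c1)c1cc(OCc9ccccc9)c(OCc9ccccc9)c(OCc9ccccc9)c1
A5 | alternative 3 | 5,7,3',4'-tetra-O-benzyl-3-O-TBS-4β-[(triisopropylsilyloxy)ethynyl]epicatechin | CC(C)[Si](C(C)C)(C(C)C)OC#C[C@H]1c2c(OCc9ccccc9)cc(OCc9ccccc9)cc2O[C@H](c2ccc(OCc9ccccc9)c(OCc9ccccc9)c2)[C@@H]1O[Si](C)(C)C(C)(C)C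
A6 | alternative 3 | 3-(benzyloxy)cyclobut-2-en-1-one | O=C1C=C(OCc2ccccc2)C1
A7 | alternative 3 | 2-(protected epicatechin-4β-yl)-5-benzyloxy-3-(triisopropylsilyloxy)phenol | Oc1cc(OCc9ccccc9)cc(O[Si](C(C)C)(C(C)C)C(C)C)c1[C@H]1c2c(OCc9ccccc9)cc(OCc9ccccc9)cc2O[C@H](c2ccc(OCc9ccccc9)c(OCc9ccccc9)c2)[C@@H]1O[Si](C)(C)C(C)(C)C
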